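(Readings and results were computed for substances that don't exist; noise was put on by code.)

Early in the grey run product reads 0% at 25.0 s, yet it reads 18% at 120 s. The curve bends upward. Between 80.0 s and 120 s the readings grow by a factor 2.57, and the squared time ratio is 2.25, with 1.5 percentage points of scatter on each reading.

common to all: solid substrate 10 mM
- ochre: partner 1.5 equiv; free catalyst 0.1 mol%; second catalyst 1.1 mol%; added ligand 0.48 mM; run made earlier
- grey: partner 1.5 equiv; free catalyst 0.1 mol%; second catalyst 2.9 mol%; added ligand 0.48 mM; run made earlier
- amber: partner 1.5 equiv; free catalyst 0.1 mol%; second catalyst 1 mol%; added ligand 0.62 mM; run made earlier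
- delta: partner 1.50 equiv; free catalyst 0.025 mol%; second catalyst 1 mol%; added ligand 0.48 mM; time 2.5 min
- alpha: partner 1.50 equiv; free catalyst 0.1 mol%; second catalyst 2 mol%; added ligand 0.48 mM; time 2.5 min
- beta: partner 1.50 equiv; free catalyst 0.05 mol%; second catalyst 1 mol%; added ligand 0.80 mM; time 2.5 min
- theta: partner 1.50 equiv; free catalyst 0.1 mol%; second catalyst 1 mol%; added ligand 0.48 mM; time 2.5 min

| run | time / s | product / % |
|---|---|---|
| ochre | 10.0 | 0 |
| ochre | 15.0 | 2 |
| ochre | 30.0 | 1 |
| ochre | 60.0 | 0 |
| ochre | 120 | 7 |
| grey | 10.0 | 0 |
| grey | 25.0 | 0 |
| grey | 50.0 | 3 |
| grey | 80.0 | 7 |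
| grey | 120 | 18 |
| amber | 10.0 | 1 |
| amber | 25.0 | 0 |
| amber | 50.0 | 4 |
| amber | 80.0 | 4 |
| amber | 120 | 7 |

(scatter of a reading: 1.5 percentage points)

- the flasks put in order of amount of product, in percent of the solid substrate charged, best first, at 2.5 min (delta / alpha / beta / theta)
- the amount of product, in percent of the solid substrate charged of the flask you put first, at 2.5 min
- the amount of product, in percent of the solid substrate charged of the flask you put last, at 2.5 min

Two chemists, Ines and Paul, dispute that bend, but they share one yardstick. At 120 s grey reads 2.57 times what ochre reads, and grey's second catalyst is 2.64 times ochre's. So product looks proportional to second catalyst. Scale grey's last reading to 1 mol% of second catalyst and by the squared time to 2.5 min. That gives 9.70%, the unit yield: the product expected at 2.5 min from 1 mol% of second catalyst and 0.1 mol% of free catalyst. Both chemists take it as their value for theta.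

Ines holds that free catalyst feeds open intermediate at a steady rate, so [open intermediate] grows with time and product with its square. Product then also follows free catalyst. Alpha has twice theta's second catalyst and should give 19.4%. Delta has a quarter of theta's free catalyst and should give 2.42%. Beta, before its extra ligand is counted, should give 4.85%.

Paul holds that the bend is the solid substrate entering solution, with free catalyst a bystander. Delta and beta then stay near the unit yield. No earlier run changes free catalyst, so the readings cannot silence him.

The forecast takes the bend as a slowly dissolving solid, as Paul does, but scales product with free catalyst, as Ines does: it gives alpha > theta > beta > delta, 19% and 2.4%, and says “Rate should be about proportional to free catalyst, which is a guess”. The flasks give alpha > theta > beta > delta: alpha 15.8%, theta 9.59%, beta 4.98%, delta 2.58%.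

    solid substrate ⇌ starting material, rate k1*(cs1 - [starting material]) while solid is left; crystals form when [starting material] > cs1 (solubility = 7.90 mM, k = 0.190 s⁻¹)
    second catalyst + added ligand ⇌ idle complex, settled at all times (K = 87.0 L mol⁻¹)
    partner + catalyst intermediate → second catalyst + product (k = 410 L mol⁻¹ s⁻¹)
    open intermediate → decomposed reagent (k = 0.00820 s⁻¹)
    second catalyst + open intermediate ⇌ catalyst intermediate (K = 9.60 L mol⁻¹, k = 3300 L mol⁻¹ s⁻¹)
    starting material + free catalyst → free catalyst + open intermediate (k = 400 L mol⁻¹ s⁻¹)

The unit yield over the free-catalyst ratio gives 2.42% against delta's 2.58%, and 4.85% against beta's 4.98%. In delta the dissolving ran first, half its turnover done by 0.0740 min, and [starting material] then stood at 78.6% at 1.25 min and 78.6% at 2.50 min, a steady, zero-order feed, while half of the decomposition came by 1.65 min. Paul's picture belongs to the late stretch: at 25.0 min theta, with solid substrate at 0% and starting material at 0.262%, holds product 36.9%, and delta, on a quarter of the free catalyst, holds 28.4%.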